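**Plan**
- Retrosynthesis: cut the two C7–O bonds of the 1,4-dioxane (the C2-symmetric dimer falls into two molecules of one 6α-silyloxy-7-ketone), then C6–O and C7=O (back to ferruginol methyl ether), then C2–C3 of ring A (metathesis), then C5–C10 (Ireland–Claisen ring contraction of an isochroman-3-one), last C7–C6 (alkenylzinc addition to an aryl aldehyde).
- Forward: ring C is bought as thymol methyl ether; a lactone is built on C8/C9; ring B arises from it in the key step; ring A follows by ring-closing metathesis; C7 and C6 are then oxidised and a reductive cyclodimerisation closes the dioxane.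
- Enabling feature: the angular carbon C20 on C10 and the benzylic carbon C7 lie 1,4 across ring B, so an ester bridge C20(=O)–O–C7 makes C10 an enolate carbon and C5 the far end of the allyl unit C7–C6=C5, a six-atom array for a [3,3] shift.
- Stereochemistry: the C7 carbinol centre is set by ligand-controlled addition and is relayed to C10 and C5 in the [3,3] shift (fixed ketene acetal geometry, E alkene, enforced boat); C6–O comes from α-face epoxidation of the 6-ene silyl enol ether; C7–O of the dioxane from axial hydride delivery; both halves come from one enantiomer.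

Key step: step 8

Remark: atoms are numbered as in abietane; thymol methyl ether and methyl 2,2-dimethylbut-3-enoate are taken as purchasable (the ester is otherwise one esterification from the commercial acid).

**Step 1**
Reactants: 1 thymol methyl ether
Product: 2 1-bromo-4-methoxy-2-methyl-5-(propan-2-yl)benzene
Conditions: NBS, MeCN, 0 °C → rt
Reagents that add atoms: N-bromosuccinimide, O=C1CCC(=O)N1Br
Why: Electrophilic aromatic bromination, in which the methoxy group directs para so that bromine enters next to the ring methyl group at the later C8.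

**Step 2**
Reactants: 2 1-bromo-4-methoxy-2-methyl-5-(propan-2-yl)benzene
Product: 4 4-methoxy-2-methyl-5-(propan-2-yl)benzoic acid, via aryllithium 3 (not isolated)
Conditions: n-BuLi, THF, −78 °C; CO2; aq HCl
Reagents that add atoms: carbon dioxide, O=C=O
Why: Bromine–lithium exchange followed by carboxylation of the aryllithium installs the carbon that becomes C7 at the acid oxidation level.

**Step 3**
Reactants: 4 4-methoxy-2-methyl-5-(propan-2-yl)benzoic acid
Product: 6 4-methoxy-2-(2-methoxy-2-oxoethyl)-5-(propan-2-yl)benzoic acid, via dilithio dianion 5 (not isolated)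
Conditions: LiN(iPr)2 (3.2 equiv), THF, −78 → 0 °C; (MeO)2CO, −78 °C → rt; aq HCl
Reagents that add atoms: dimethyl carbonate, COC(=O)OC
Why: Lateral lithiation of the o-toluate dianion and C-acylation with dimethyl carbonate should give the homophthalic half ester that carries C10 and C20.

**Step 4**
Reactants: 6 4-methoxy-2-(2-methoxy-2-oxoethyl)-5-(propan-2-yl)benzoic acid
Product: 8 methyl 2-[2-formyl-5-methoxy-4-(propan-2-yl)phenyl]acetate, via acid chloride 7 (not isolated)
Conditions: (COCl)2, DMF (cat.), CH2Cl2, 0 °C → rt; then LiAlH(OtBu)3, THF, −78 °C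
Reagents that add atoms: none
Why: Chemoselective reduction of an acid chloride to the aldehyde by the hindered hydride LiAlH(OtBu)3 at low temperature should leave the methyl ester untouched.

**Step 5**
Reactants: 9 methyl 2,2-dimethylbut-3-enoate
Product: 11 3,3-dimethylpent-1-en-4-yne, via aldehyde 10 (not isolated)
Conditions: iBu2AlH, CH2Cl2, −78 °C; then MeOH, K2CO3, dimethyl (1-diazo-2-oxopropyl)phosphonate, −78 °C → rt
Reagents that add atoms: dimethyl (1-diazo-2-oxopropyl)phosphonate, CC(=O)C(=[N+]=[N-])P(=O)(OC)OC
Why: Partial ester reduction and Ohira–Bestmann (Seyferth–Gilbert) homologation of the non-enolisable aldehyde in one flask should give the terminal alkyne without isolation of the volatile aldehyde.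

**Step 6**
Reactants: 8 methyl 2-[2-formyl-5-methoxy-4-(propan-2-yl)phenyl]acetate; 11 3,3-dimethylpent-1-en-4-yne
Product: 15 (1S)-1-[(1E)-3,3-dimethylpenta-1,4-dien-1-yl]-6-methoxy-7-(propan-2-yl)isochroman-3-one, via alkenylzirconocene chloride 12 (not isolated), via alkenyl(methyl)zinc 13 (not isolated), via hydroxy ester 14 (not isolated)
Conditions: 11, Cp2Zr(H)Cl, CH2Cl2, rt; Me2Zn, toluene, −65 °C; (−)-MIB (10 mol %), 8, −30 °C; aq NH4Cl; then TsOH (cat.), CH2Cl2, rt
Reagents that add atoms: none
Why: Syn hydrozirconation of the alkyne (faster than that of the neopentyl-type vinyl group) fixes the E alkene, zirconium-to-zinc transmetalation gives an alkenylzinc whose amino-alcohol-catalysed 1,2-addition should take place on the Si face of the aldehyde to set the (S)-carbinol centre at C7, and acid-catalysed lactonisation of the hydroxy ester closes the isochromanone.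

**Step 7**
Reactants: 15 (1S)-1-[(1E)-3,3-dimethylpenta-1,4-dien-1-yl]-6-methoxy-7-(propan-2-yl)isochroman-3-one
Product: 17 (1S)-4-allyl-1-[(1E)-3,3-dimethylpenta-1,4-dien-1-yl]-6-methoxy-7-(propan-2-yl)isochroman-3-one (both C4 epimers), via lithium enolate 16 (not isolated)
Conditions: LiN(iPr)2, THF, −78 °C; allyl bromide, −78 → −20 °C
Reagents that add atoms: allyl bromide, C=CCBr
Why: Alkylation of the lactone enolate at the benzylic α-carbon (the later C10) gives an epimer mixture that is of no consequence because this carbon becomes trigonal in the next step.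

**Step 8**
Reactants: 17 (1S)-4-allyl-1-[(1E)-3,3-dimethylpenta-1,4-dien-1-yl]-6-methoxy-7-(propan-2-yl)isochroman-3-one
Product: 21 [(1R,2S)-1-allyl-7-methoxy-2-(2-methylbut-3-en-2-yl)-6-(propan-2-yl)-1,2-dihydronaphthalen-1-yl]methanol, via potassium enolate 18 (not isolated), via silyl ketene acetal 19 (not isolated), via silyl ester 20 (not isolated)
Conditions: KN(SiMe3)2, THF/DMPU, −78 °C; t-BuMe2SiCl, −78 °C → rt; toluene, 90 °C; then LiAlH4, Et2O, 0 °C
Reagents that add atoms: none
Why: Deprotonation at the benzylic lactone carbon (C10) and O-silylation give the cyclic, geometry-fixed silyl ketene acetal 19, in which O–C20(OSi)=C10 and the allyl unit C7–C6=C5 form the six-atom array of an Ireland–Claisen rearrangement; the concerted suprafacial [3,3] shift breaks the benzylic–allylic C7–O bond and makes C5–C10. The closest known reaction type is the ester-enolate Claisen ring contraction of alkenyl lactones to cycloalkene carboxylic acids. Ring B (six-membered) closes through a boat-like, bicyclo[2.2.2]-shaped six-centre transition state in which the arene bridges C10 and C7; a chair is geometrically excluded, so the lactone ring is exchanged for the carbocycle and the carboxyl carbon stays on C10. The quaternary centre C10 is controlled by the C7 carbinol centre, because the alkenyl arm can only reach the ketene acetal from the face it occupies, which leaves the carboxyl carbon (the later C20 methyl) on the face that held the ring oxygen; C5 is controlled by the E geometry of the alkene, which in the enforced boat turns H5 inward and the tertiary alkyl group outward, so that H5 ends anti to C20 (the trans A/B pattern). The step needs the [3,3] path rather than ionisation of the doubly activated C7–O bond or a 1,3-shift, and complete chirality transfer; the fixed ketene acetal geometry, the single accessible boat and a temperature below that of Cope rearrangement of the product 1,5-diene should secure this, and LiAlH4 then reduces the silyl ester in the same flask.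

**Step 9**
Reactants: 21 [(1R,2S)-1-allyl-7-methoxy-2-(2-methylbut-3-en-2-yl)-6-(propan-2-yl)-1,2-dihydronaphthalen-1-yl]methanol
Product: 23 12-methoxyabieta-8,11,13-trien-20-ol, via tricyclic diene 22 (not isolated)
Conditions: second-generation Grubbs catalyst RuCl2(=CHPh)(PCy3)(H2IMes) (5 mol %), CH2Cl2, 40 °C; then H2 (7 bar), 70 °C
Reagents that add atoms: none
Why: Ring-closing metathesis of the allyl and vinyl groups closes ring A with loss of ethylene, and the ruthenium residue, turned into a hydride under H2, should hydrogenate both disubstituted alkenes (tandem metathesis–hydrogenation) without creating a stereocentre.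

**Step 10**
Reactants: 23 12-methoxyabieta-8,11,13-trien-20-ol
Product: 24 12-methoxyabieta-8,11,13-trien-20-al
Conditions: Dess–Martin periodinane, NaHCO3, CH2Cl2, rt
Reagents that add atoms: none
Why: Dess–Martin oxidation of the neopentyl primary alcohol stops at the non-enolisable aldehyde under neutral, non-ionising conditions that avoid aryl migration from C10.

**Step 11**
Reactants: 24 12-methoxyabieta-8,11,13-trien-20-al
Product: 26 12-methoxyabieta-8,11,13-triene (ferruginol methyl ether), via hydrazone 25 (not isolated)
Conditions: N2H4·H2O, KOH, diethylene glycol, 130 °C; then 200 °C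
Reagents that add atoms: none
Why: Wolff–Kishner reduction (Huang-Minlon procedure) through the hydrazone turns the angular aldehyde into the C20 methyl group under basic conditions, which avoid the cationic 1,2-aryl shift open to C20 leaving groups.

**Step 12**
Reactants: 26 12-methoxyabieta-8,11,13-triene
Product: 27 12-methoxyabieta-8,11,13-trien-7-one (sugiol methyl ether)
Conditions: CrO3, AcOH/H2O, rt
Reagents that add atoms: chromium trioxide, O=[Cr](=O)=O
Why: Benzylic oxidation with CrO3 at C7, the methylene para to the methoxy group, is the standard conversion of ferruginol ethers into sugiol ethers.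

**Step 13**
Reactants: 27 12-methoxyabieta-8,11,13-trien-7-one
Product: 30 12-methoxy-6α-(trimethylsilyloxy)abieta-8,11,13-trien-7-one, via silyl enol ether 28 (not isolated), via silyloxy epoxide 29 (not isolated)
Conditions: Me3SiOTf, Et3N, CH2Cl2, 0 °C; then dimethyldioxirane, acetone/CH2Cl2, −40 °C → rt
Reagents that add atoms: trimethylsilyl triflate, C[Si](C)(C)OS(=O)(=O)C(F)(F)F; dimethyldioxirane, CC1(C)OO1
Why: Rubottom oxidation, in which the 6-ene silyl enol ether is epoxidised on the α face because the β face of C6 is screened by the axial C19 and C20 methyl groups, and the silyloxy epoxide opens by 1,4-silyl shift to the 6α-silyloxy ketone.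

**Step 14**
Reactants: 30 12-methoxy-6α-(trimethylsilyloxy)abieta-8,11,13-trien-7-one (two molecules)
Product: 32 CNP0327150.1 (two 12-methoxyabieta-8,11,13-triene units joined through a 1,4-dioxane by O bridges from C6α of each unit to C7β of the other), via open monoether 31 (not isolated)
Conditions: Me3SiOTf (0.2 equiv), Et3SiH (3 equiv), CH2Cl2 (0.5 M), −78 → −20 °C
Reagents that add atoms: none
Why: Twofold reductive etherification of a ketone by a trimethylsilyl ether (silyl triflate catalysis, hydride from Et3SiH), in which the C6 silyl ether of one molecule adds to the activated C7 ketone of the other and the resulting aryl-conjugated oxocarbenium ion, which is not a free benzylic cation open to 1,2-hydride shift, should be reduced by axial hydride delivery on the α face to the 7β ether, first between two molecules and then in the ring-closing sense, so that the all-trans-fused 1,4-dioxane results.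

**Compound list**
1 | thymol methyl ether (2-isopropyl-5-methylanisole) | COc1cc(C)ccc1C(C)C | starting material
2 | 1-bromo-4-methoxy-2-methyl-5-(propan-2-yl)benzene | COc1cc(C)c(Br)cc1C(C)C | intermediate
3 | [4-methoxy-2-methyl-5-(propan-2-yl)phenyl]lithium | COc1cc(C)c([Li])cc1C(C)C | intermediate
4 | 4-methoxy-2-methyl-5-(propan-2-yl)benzoic acid | COc1cc(C)c(C(=O)O)cc1C(C)C | intermediate
5 | dilithio dianion of 4 (lithium carboxylate, benzylic lithium) | COc1cc(C[Li])c(C(=O)O[Li])cc1C(C)C | intermediate
6 | 4-methoxy-2-(2-methoxy-2-oxoethyl)-5-(propan-2-yl)benzoic acid | COC(=O)Cc1cc(OC)c(C(C)C)cc1C(=O)O | intermediate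
7 | methyl 2-[2-(chlorocarbonyl)-5-methoxy-4-(propan-2-yl)phenyl]acetate | COC(=O)Cc1cc(OC)c(C(C)C)cc1C(Cl)=O | intermediate
8 | methyl 2-[2-formyl-5-methoxy-4-(propan-2-yl)phenyl]acetate | COC(=O)Cc1cc(OC)c(C(C)C)cc1C=O | intermediate
9 | methyl 2,2-dimethylbut-3-enoate | COC(=O)C(C)(C)C=C | starting material
10 | 2,2-dimethylbut-3-enal | O=CC(C)(C)C=C | intermediate
11 | 3,3-dimethylpent-1-en-4-yne | C#CC(C)(C)C=C | intermediate
12 | chloro[(1E)-3,3-dimethylpenta-1,4-dien-1-yl]zirconocene (cyclopentadienyl rings drawn sigma-bonded) | Cl[Zr](/C=C/C(C)(C)C=C)(C1C=CC=C1)C1C=CC=C1 | intermediate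
13 | [(1E)-3,3-dimethylpenta-1,4-dien-1-yl](methyl)zinc | C[Zn]/C=C/C(C)(C)C=C | intermediate
14 | methyl 2-{2-[(1S,2E)-1-hydroxy-4,4-dimethylhexa-2,5-dien-1-yl]-5-methoxy-4-(propan-2-yl)phenyl}acetate | COC(=O)Cc1cc(OC)c(C(C)C)cc1[C@@H](O)/C=C/C(C)(C)C=C | intermediate
15 | (1S)-1-[(1E)-3,3-dimethylpenta-1,4-dien-1-yl]-6-methoxy-7-(propan-2-yl)isochroman-3-one | COc1cc2c(cc1C(C)C)[C@H](/C=C/C(C)(C)C=C)OC(=O)C2 | intermediate
16 | lithium enolate of 15 | COc1cc2c(cc1C(C)C)[C@H](/C=C/C(C)(C)C=C)OC(O[Li])=C2 | intermediate
17 | (1S)-4-allyl-1-[(1E)-3,3-dimethylpenta-1,4-dien-1-yl]-6-methoxy-7-(propan-2-yl)isochroman-3-one, both C4 epimers | COc1cc2c(cc1C(C)C)[C@H](/C=C/C(C)(C)C=C)OC(=O)C2CC=C | intermediate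
18 | potassium enolate of 17 | COc1cc2c(cc1C(C)C)[C@H](/C=C/C(C)(C)C=C)OC(O[K])=C2CC=C | intermediate
19 | (1S)-4-allyl-3-(tert-butyldimethylsilyloxy)-1-[(1E)-3,3-dimethylpenta-1,4-dien-1-yl]-6-methoxy-7-(propan-2-yl)-1H-isochromene | COc1cc2c(cc1C(C)C)[C@H](/C=C/C(C)(C)C=C)OC(O[Si](C)(C)C(C)(C)C)=C2CC=C | intermediate
20 | tert-butyldimethylsilyl (1R,2S)-1-allyl-7-methoxy-2-(2-methylbut-3-en-2-yl)-6-(propan-2-yl)-1,2-dihydronaphthalene-1-carboxylate | COc1cc2c(cc1C(C)C)C=C[C@@H](C(C)(C)C=C)[C@]2(C(=O)O[Si](C)(C)C(C)(C)C)CC=C | intermediate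
21 | [(1R,2S)-1-allyl-7-methoxy-2-(2-methylbut-3-en-2-yl)-6-(propan-2-yl)-1,2-dihydronaphthalen-1-yl]methanol | COc1cc2c(cc1C(C)C)C=C[C@@H](C(C)(C)C=C)[C@]2(CO)CC=C | intermediate
22 | 12-methoxyabieta-2,6,8,11,13-pentaen-20-ol | COc1cc2c(cc1C(C)C)C=C[C@H]1C(C)(C)C=CC[C@]21CO | intermediate
23 | 12-methoxyabieta-8,11,13-trien-20-ol | COc1cc2c(cc1C(C)C)CC[C@H]1C(C)(C)CCC[C@]21CO | intermediate
24 | 12-methoxyabieta-8,11,13-trien-20-al | COc1cc2c(cc1C(C)C)CC[C@H]1C(C)(C)CCC[C@]21C=O | intermediate
25 | hydrazone of 24 | COc1cc2c(cc1C(C)C)CC[C@H]1C(C)(C)CCC[C@]21C=NN | intermediate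
26 | 12-methoxyabieta-8,11,13-triene (ferruginol methyl ether) | COc1cc2c(cc1C(C)C)CC[C@H]1C(C)(C)CCC[C@]21C | intermediate
27 | 12-methoxyabieta-8,11,13-trien-7-one (sugiol methyl ether) | COc1cc2c(cc1C(C)C)C(=O)C[C@H]1C(C)(C)CCC[C@]21C | intermediate
28 | 12-methoxy-7-(trimethylsilyloxy)abieta-6,8,11,13-tetraene | COc1cc2c(cc1C(C)C)C(O[Si](C)(C)C)=C[C@H]1C(C)(C)CCC[C@]21C | intermediate
29 | 6α,7α-epoxy-12-methoxy-7β-(trimethylsilyloxy)abieta-8,11,13-triene | COc1cc2c(cc1C(C)C)[C@]3(O[Si](C)(C)C)O[C@@H]3[C@H]1C(C)(C)CCC[C@]21C | intermediate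
30 | 12-methoxy-6α-(trimethylsilyloxy)abieta-8,11,13-trien-7-one | COc1cc2c(cc1C(C)C)C(=O)[C@H](O[Si](C)(C)C)[C@H]1C(C)(C)CCC[C@]21C | intermediate
31 | 12-methoxy-7β-[(12-methoxy-7-oxoabieta-8,11,13-trien-6α-yl)oxy]-6α-(trimethylsilyloxy)abieta-8,11,13-triene | COc1cc2c(cc1C(C)C)[C@@H](O[C@H]3C(=O)c4cc(C(C)C)c(OC)cc4[C@@]4(C)CCCC(C)(C)[C@H]34)[C@H](O[Si](C)(C)C)[C@H]1C(C)(C)CCC[C@]21C | intermediate
32 | CNP0327150.1, C2-symmetric dimer of 12-methoxyabieta-8,11,13-triene with a 1,4-dioxane formed by O bridges C6α–O–C7′β and C6′α–O–C7β | COc1cc2c(cc1C(C)C)[C@H]1O[C@H]3[C@H](O[C@@H]1[C@H]1C(C)(C)CCC[C@]21C)c1cc(C(C)C)c(OC)cc1[C@@]1(C)CCCC(C)(C)[C@H]31 | target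

**Count and risks**
Total step count: 14. Longest linear sequence: 13 steps (steps 1–4 and 6–14, from thymol methyl ether); step 5 is a one-step side branch.

Steps most likely to fail:

Step 8. The hindered, tetrasubstituted enolate may be silylated slowly or on carbon. The ketene acetal may also ionise at its benzylic–allylic C–O bond before the crowded boat is reached, in which the tertiary alkyl group on C5 eclipses the allyl group on C10. The fallback sets out from 17 and avoids enolate and silyl chemistry. The lactone is reduced with iBu2AlH at −78 °C to the lactol F1. Dehydration with MsCl and Et3N gives the neutral cyclic enol ether (1S)-4-allyl-1H-isochromene F2. Heating F2 in xylene at 140–160 °C should bring about the thermal Claisen ring contraction of a 2-alkenyl cyclic enol ether, with the same stereochemical course, to the aldehyde F3. NaBH4 reduction of F3 comes back to the route at 21.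

Step 14. Direct ionic hydrogenation of the ketone to the silyl ether or the methylene compound may outrun the slow etherification between two hindered partners, and the first hydride transfer may show poor facial selectivity. The fallback sets out from 30 and assembles the dimer before any reduction. Methanolysis (K2CO3, MeOH) gives the free ketol F4. Acid-catalysed dimerisation (camphorsulfonic acid, HC(OMe)3, MeOH), the classical behaviour of α-ketols, should give under thermodynamic control the dimeric bis(methyl ketal) F5 with axial methoxy groups. Reduction of F5 with Et3SiH and BF3·OEt2 through the two cyclic oxocarbenium ions, each taking hydride axially, comes back to the route at 32.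

Step 6. Ligand-free background addition promoted by zirconium salts may erode the enantioselectivity, and hydrozirconation of the vinyl group may compete. The fallback sets the carbinol centre by reduction instead of addition and sets out from the acid 6 (through its chloride 7) and the alkenylzirconocene 12. Acylation catalysed by CuBr·SMe2 gives the dienone F6. CBS reduction with the (R)-methyl oxazaborolidine and catecholborane is expected to give the (S)-alcohol if the ortho-substituted aryl ring acts as the larger group. This yields the hydroxy ester 14, which lactonises with TsOH and comes back to the route at 15.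

**Further compounds**
F1 | step 8 | (1S)-4-allyl-1-[(1E)-3,3-dimethylpenta-1,4-dien-1-yl]-6-methoxy-7-(propan-2-yl)isochroman-3-ol (lactol) | COc1cc2c(cc1C(C)C)[C@H](/C=C/C(C)(C)C=C)OC(O)C2CC=C
F2 | step 8 | (1S)-4-allyl-1-[(1E)-3,3-dimethylpenta-1,4-dien-1-yl]-6-methoxy-7-(propan-2-yl)-1H-isochromene | COc1cc2c(cc1C(C)C)[C@H](/C=C/C(C)(C)C=C)OC=C2CC=C
F3 | step 8 | (1R,2S)-1-allyl-7-methoxy-2-(2-methylbut-3-en-2-yl)-6-(propan-2-yl)-1,2-dihydronaphthalene-1-carbaldehyde | COc1cc2c(cc1C(C)C)C=C[C@@H](C(C)(C)C=C)[C@]2(C=O)CC=C
F4 | step 14 | 6α-hydroxy-12-methoxyabieta-8,11,13-trien-7-one | COc1cc2c(cc1C(C)C)C(=O)[C@H](O)[C@H]1C(C)(C)CCC[C@]21C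
F5 | step 14 | dimeric bis(methyl ketal) of F4, the target skeleton with 7α-methoxy groups on both C7 atoms | COc1cc2c(cc1C(C)C)[C@@]1(OC)O[C@H]3[C@](OC)(O[C@@H]1[C@H]1C(C)(C)CCC[C@]21C)c1cc(C(C)C)c(OC)cc1[C@@]1(C)CCCC(C)(C)[C@H]31
F6 | step 6 | methyl 2-{2-[(2E)-4,4-dimethylhexa-2,5-dienoyl]-5-methoxy-4-(propan-2-yl)phenyl}acetate | COC(=O)Cc1cc(OC)c(C(C)C)cc1C(=O)/C=C/C(C)(C)C=C
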